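All runs stem from a simulated flask from invented constants; noise was put on by code.

More monomer went into chains in the first 2.00 min of the south run (27.6 %) than in the next 6.00 min (7.5 percentage points), so we have a burst followed by a crawl, and the flask must be reckoned through both.

- south: free monomer 5.0 × 10⁻⁴ M; initiator 50 µM; run made earlier
- flask: free monomer 5.0 × 10⁻⁴ M; initiator 25 µM; time 40 min

- south (time / min: monomer in chains / %, free monomer / %): 2.00: 27.6, 71.9; 4.00: 30.3, 68.6; 6.00: 33.0, 65.9; 8.00: 35.1, 65.3

(scatter of a reading: 0.5 percentage points)

- average number of monomer units in a chain (chains begun, living or dead) at 40 min
- part of the free monomer that has reacted at 40 min

- the average divides the monomer in chains by the number of chains begun, living and dead together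
- the earlier runs were read with a standard deviation of 0.5 percentage points
- on the list of suspects stand: 2 living end -> dead end; monomer in chains + living end -> free monomer + living end; free monomer + living end -> monomer in chains + living end; free monomer + initiator -> living end + monomer in chains
- the earlier runs do not show the number of chains; that part of a forecast is a guess
- no earlier run changes the charge of initiator; that part of a forecast is a guess

First, what does a chain cost? We guess that each initiator begins one chain and takes one monomer unit, since the runs do not count chains. Its share s of the free monomer charged is then 10.0 % in the south run and 5.00 % in the flask, and the average chain is c/s, or c times 20.0 in the flask, where c is the part reacted.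

Next, how quickly does the crawl fade? Between 2.00 min and 8.00 min, the south readings of free monomer give, as a reading, the power of time by which free monomer falls, our fade exponent n: 0.0695.

Finally, what does halving the initiator change? If living ends die in pairs (termination), the time they take to thin out goes as one over their starting number. Taking the living ends of each flask to start from its charge of initiator, we guess that the flask at 40 min matches the south curve, carried on by n beyond its last reading to 20.0 min, rescaled by (1 − s). Our estimate of free monomer in the flask at 40 min is then 64.7 %, so c is 35.3 % and the average chain 7.06.

The forecast stands above our reckoning at 7.4 and 37 %, with the words “This looks like fast initiation followed by living ends dying pairwise”.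

The flask gives 7.42 and 37.1 %.

    2 living end → dead end (k = 422 M⁻¹ s⁻¹)
    monomer in chains + living end → free monomer + living end, rate k2*[living end] as long as [monomer in chains] is above zero (k = 0.0570 s⁻¹)
    free monomer + living end → monomer in chains + living end, rate k3*[living end]*[free monomer] (k = 240 M⁻¹ s⁻¹)
    free monomer + initiator → living end + monomer in chains (k = 1210 M⁻¹ s⁻¹)

With the pairwise step struck out, c in the flask is 52.5 %. Carrying n from 40 min to 400 min gives c = 46.4 %, and the flask left that long stands at 44.5 %.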